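The data stem from a simulated flask on assumed constants; scatter was added.

3 questions stood over this flask, each about a charge that no run had changed.

| setting | east | flask |
|---|---|---|
| starting material | 24 mM | 24 mM |
| second substrate | 24 mM | 24.0 mM |
| free catalyst | 0.86 mM | 0.86 mM |
| impurity | 0.25 mM | 0.25 mM |
| remark | the very flask that is asked about, followed so far |  |

east run (percent of the starting material charged)

| time / min | target / % | starting material / % |
|---|---|---|
| 0.250 | 1.1 | 96.3 |
| 0.417 | 3.2 | 94.4 |
| 0.833 | 9.2 | 87.4 |
| 1.50 | 18.5 | 82.9 |
| 3.00 | 32.4 | 67.0 |

(each reading ± 1 percentage point)

- the numbers in the tables scatter with a standard deviation of 1 percentage point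
- no earlier run changes the charge of free catalyst; that part of a forecast is a guess
- no earlier run changes the charge of second substrate; that part of a forecast is a guess

- apparent order in free catalyst when 30 % of the starting material are converted (percent change of the rate of making target for one percent more free catalyst charged)
- apparent order in second substrate when 30 % of the starting material are converted (percent change of the rate of making target for one percent more second substrate charged)
- factor on the rate of making target when 30 % of the starting material are converted if second substrate is charged twice over

The east run is this same flask, so its readings gave me a time course but no order. Its last one, 67.0 % of starting material left after 3.00 min, lay close to the 30 % conversion in question.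

So I followed one impurity molecule. I assumed that it met free catalyst and took that molecule out of the round for good, as a stoichiometric poison. This folds the charges into one number: 0.291, the dead share, the impurity charged over the free catalyst charged. On that assumption it is the fraction of the catalyst charge that ends up outside the round. If the rate follows the survivors, the catalyst charge minus the impurity charge, then one percent more catalyst gives more than one percent more survivors, and the order in free catalyst reads 1.41, one over one minus the dead share. Was one number enough? No: second substrate stands nowhere in it, so it gave me nothing on the other 2 questions.

The forecast said 1.1 (0.8 to 1.5) for free catalyst, lower than my figure. For second substrate it said 0.95 (0.4 to 1.45), and 1.7 (1.25 to 2.45) on doubling, with the warning: “Neither charge was varied, so the forecasts are guesses.”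

The flask gave 1.4 in free catalyst, −0.41 in second substrate, and a factor 0.711 on doubling: at that conversion, more second substrate slowed the making of target.

    second substrate + free catalyst ⇌ catalyst intermediate B (K = 52.0 M⁻¹, k = 750 M⁻¹ s⁻¹)
    catalyst intermediate B → free catalyst + second product (k = 0.120 s⁻¹)
    catalyst intermediate A → free catalyst + target (k = 0.360 s⁻¹)
    starting material + free catalyst ⇌ catalyst intermediate A (K = 91.0 M⁻¹, k = 13.0 M⁻¹ s⁻¹)
    free catalyst + impurity → spent catalyst (k = 1000 M⁻¹ s⁻¹)

The dead share left 70.9 % of the catalyst charge in the round. After 1.50 min the flask held 14.0 % of the catalyst charge as catalyst intermediate A, 29.5 % as catalyst intermediate B, more than as A, 27.4 % as free catalyst and 29.1 % as spent catalyst. The largest single effect on the negative order was second substrate binding free catalyst, both ways: the run without that reaction shows an order of 0 in place of −0.41.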